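**Retrosynthetic overview**

1. Target 40 ⇐ cleavage of sixteen methyl ethers of tetraphenol 39 ⇐ four-fold Baeyer–Villiger oxidation of tetra-aldehyde 37 ⇐ SNAr union at the D2–O–E1 bond of tetramer ABCD 23 (free D2 phenol) with the fluoro tetra-aldehyde EFGH 36.
2. The feature the plan rests on: ring D (and likewise rings B and F) carries five contiguous oxygens on D4, D5, D6, D1 and D2 and one hydrogen on D3. That is the footprint of a squarate-derived 4-(1-methoxyvinyl)cyclobutenone: the four squarate carbons become D1, D6, D5 and D2, the vinyl carbons D4 and D3.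
3. 23 ⇐ thermal ring expansion (new D2–D3 bond) of cyclobutenone 20 ⇐ 1-methoxyvinyllithium addition and O-methylation on aryl methyl squarate 18 ⇐ trimer phenol 17 + squaric ester chloride 2.
4. Rings C, E and G come from 2-fluoroisophthalaldehydes: the phenol released by each ring expansion displaces fluoride, and the formyl groups later become OH by Baeyer–Villiger oxidation. Rings A and H are bought phenols.
5. Order of ring formation: ring B (step 4), ring D (step 12), ring F (step 17); all other rings enter as arenes.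

Key step: step 12

Assumption: rings are lettered A to H from the 3,5-dihydroxyphenoxy end, each ring numbered from the carbon bonded to the oxygen that links it to the preceding ring; the target has no stereocentre, and cyclobutenones 7, 20 and 28 are used as racemates whose only stereocentre disappears on aromatisation.

**Route**

Step 1
Reactants: 1 3,4-dichlorocyclobut-3-ene-1,2-dione (squaryl dichloride)
Product: 2 3-chloro-4-methoxycyclobut-3-ene-1,2-dione
Conditions: MeOH (1.0 equiv), CH2Cl2, 0 °C → rt, N2 stream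
Reagents that add atoms: methanol, CO
Why: Alcoholysis of a vinylogous acid chloride by addition–elimination; the first methoxy group turns the product into a vinylogous ester chloride that is clearly less electrophilic than 1, so one equivalent of methanol should stop at the mono-ester chloride.

Step 2
Reactants: 3 3,5-dimethoxyphenol; 2 3-chloro-4-methoxycyclobut-3-ene-1,2-dione
Product: 4 3-(3,5-dimethoxyphenoxy)-4-methoxycyclobut-3-ene-1,2-dione
Conditions: iPr2NEt, CH2Cl2, −78 → 0 °C (3 added to 1.2 equiv of 2)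
Reagents that add atoms: none
Why: Vinylogous acyl substitution (addition–elimination) at the chloride-bearing carbon; chloride is by far the best leaving group, attack at the methoxy-bearing carbon only expels the phenoxide again, and the amine-buffered low temperature favours O- over C-acylation of the electron-rich phenol.

Step 3
Reactants: 4 3-(3,5-dimethoxyphenoxy)-4-methoxycyclobut-3-ene-1,2-dione; 5 methyl vinyl ether
Product: 7 (±)-2-(3,5-dimethoxyphenoxy)-3,4-dimethoxy-4-(1-methoxyethenyl)cyclobut-2-en-1-one, via lithium cyclobutenolate 6 (not isolated)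
Conditions: 5 (3 equiv), t-BuLi, THF, −78 → 0 °C; then 4, −78 °C; then MeOTf, −78 → 0 °C
Reagents that add atoms: methyl trifluoromethanesulfonate (MeOTf), COS(=O)(=O)C(F)(F)F
Why: 1,2-Addition of an organolithium to a squarate ester with in-situ O-methylation of the alkoxide; the carbonyl vinylogous to the weaker aryloxy donor (and next to the small methoxy-bearing carbon) is the more electrophilic and less hindered one, and the new quaternary centre is formed racemic, which is irrelevant because it is lost in step 4.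

Step 4
Reactants: 7 (±)-2-(3,5-dimethoxyphenoxy)-3,4-dimethoxy-4-(1-methoxyethenyl)cyclobut-2-en-1-one
Product: 10 2-(3,5-dimethoxyphenoxy)-3,4,5-trimethoxyphenol (dimer AB), via dienylketene 8 (not isolated), via cyclohexadienone 9 (not isolated)
Conditions: toluene (degassed, 0.02 M), 110 °C, Ar
Reagents that add atoms: none
Why: Thermal rearrangement of a 4-alkenyl-4-alkoxycyclobutenone (Moore rearrangement): 4π ring opening with the C4 methoxy group rotating outward, 6π electrocyclisation of the dienylketene and enolisation should give ring B with B2 as the only free phenol.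

Step 5
Reactants: 11 2-fluoroisophthalaldehyde
Product: 12 5-bromo-2-fluoroisophthalaldehyde
Conditions: NBS (1.1 equiv), conc. H2SO4, 60 °C
Reagents that add atoms: N-bromosuccinimide (NBS), O=C1CCC(=O)N1Br
Why: Electrophilic aromatic bromination of a deactivated arene; C5 is meta to both formyl groups and para to fluorine, so it is the only position that all three substituents direct to.

Step 6
Reactants: 10 2-(3,5-dimethoxyphenoxy)-3,4,5-trimethoxyphenol; 12 5-bromo-2-fluoroisophthalaldehyde
Product: 13 5-bromo-2-[2-(3,5-dimethoxyphenoxy)-3,4,5-trimethoxyphenoxy]benzene-1,3-dicarbaldehyde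
Conditions: K2CO3, DMF, rt
Reagents that add atoms: none
Why: Nucleophilic aromatic substitution (SNAr); the fluoride is activated by two ortho formyl groups, while the bromide, meta to both, is inert.

Step 7
Reactants: 13 5-bromo-2-[2-(3,5-dimethoxyphenoxy)-3,4,5-trimethoxyphenoxy]benzene-1,3-dicarbaldehyde
Product: 15 5-bromo-2-[2-(3,5-dimethoxyphenoxy)-3,4,5-trimethoxyphenoxy]benzene-1,3-diol, via bis-formate 14 (not isolated)
Conditions: mCPBA (3 equiv), CH2Cl2, 0 °C → rt; then MeOH, Et3N (cat.), rt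
Reagents that add atoms: 3-chloroperbenzoic acid (mCPBA), OOC(=O)c1cccc(Cl)c1
Why: Baeyer–Villiger oxidation of aryl aldehydes in which the ortho aryloxy donor favours aryl over hydride migration, followed by methanolysis of the two aryl formates.

Step 8
Reactants: 15 5-bromo-2-[2-(3,5-dimethoxyphenoxy)-3,4,5-trimethoxyphenoxy]benzene-1,3-diol
Product: 16 1-(4-bromo-2,6-dimethoxyphenoxy)-2-(3,5-dimethoxyphenoxy)-3,4,5-trimethoxybenzene
Conditions: MeI, K2CO3, acetone, 50 °C
Reagents that add atoms: iodomethane (MeI), CI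
Why: Williamson O-methylation of both phenols, which caps ring C so that later only one phenol per fragment is free.

Step 9
Reactants: 16 1-(4-bromo-2,6-dimethoxyphenoxy)-2-(3,5-dimethoxyphenoxy)-3,4,5-trimethoxybenzene
Product: 17 4-[2-(3,5-dimethoxyphenoxy)-3,4,5-trimethoxyphenoxy]-3,5-dimethoxyphenol (trimer ABC)
Conditions: Pd2(dba)3 (2 mol %), tBuXPhos (8 mol %), KOH, 1,4-dioxane/H2O, 100 °C; then dilute aq. HCl
Reagents that add atoms: potassium hydroxide, [K+].[OH-]
Why: Palladium-catalysed hydroxylation of an aryl bromide (Buchwald-type C–O coupling with hydroxide); the bromide has no ortho substituent, and methyl and diaryl ethers are stable to aqueous KOH.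

Step 10
Reactants: 17 4-[2-(3,5-dimethoxyphenoxy)-3,4,5-trimethoxyphenoxy]-3,5-dimethoxyphenol; 2 3-chloro-4-methoxycyclobut-3-ene-1,2-dione
Product: 18 3-{4-[2-(3,5-dimethoxyphenoxy)-3,4,5-trimethoxyphenoxy]-3,5-dimethoxyphenoxy}-4-methoxycyclobut-3-ene-1,2-dione
Conditions: iPr2NEt, CH2Cl2, −78 → 0 °C (17 added to 1.3 equiv of 2)
Reagents that add atoms: none
Why: The same vinylogous acyl substitution as in step 2; the C4 phenol of ring C has two ortho hydrogens and is unhindered, and chloride is the only group that leaves.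

Step 11
Reactants: 18 aryl methyl squarate of trimer ABC; 5 methyl vinyl ether
Product: 20 (±)-2-{4-[2-(3,5-dimethoxyphenoxy)-3,4,5-trimethoxyphenoxy]-3,5-dimethoxyphenoxy}-3,4-dimethoxy-4-(1-methoxyethenyl)cyclobut-2-en-1-one, via lithium cyclobutenolate 19 (not isolated)
Conditions: 5 (3 equiv), t-BuLi, THF, −78 → 0 °C; then 18, −78 °C; then MeOTf, −78 → 0 °C
Reagents that add atoms: methyl trifluoromethanesulfonate (MeOTf), COS(=O)(=O)C(F)(F)F
Why: Organolithium 1,2-addition to a squarate ester and in-situ O-methylation, as in step 3; attack at the carbonyl vinylogous to the aryloxy group places the sp3 carbon next to the methoxy-bearing carbon and leaves the ketone next to the aryloxy-bearing carbon, which fixes the oxygen pattern of ring D, and the quaternary centre is racemic and transient.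

Step 12
Reactants: 20 (±)-2-(trimer ABC-oxy)-3,4-dimethoxy-4-(1-methoxyethenyl)cyclobut-2-en-1-one
Product: 23 2-{4-[2-(3,5-dimethoxyphenoxy)-3,4,5-trimethoxyphenoxy]-3,5-dimethoxyphenoxy}-3,4,5-trimethoxyphenol (tetramer ABCD), via dienylketene 21 (not isolated), via cyclohexadienone 22 (not isolated)
Conditions: toluene (degassed, 0.01 M), 110 °C, Ar
Reagents that add atoms: none
Why: Heating opens the C1–C4 bond of 20 in a conrotatory 4π electrocyclic step in which the C4 methoxy donor rotates outward, so the 1-methoxyvinyl group sits cis to the ketene in dienylketene 21. A thermally allowed disrotatory 6π electrocyclisation then joins the ketene carbon to the vinyl CH2 (the D2–D3 bond) and closes ring D as cyclohexa-2,4-dienone 22, which enolises irreversibly to phenol 23. The closest known reaction type is the thermal rearrangement of squarate-derived 4-alkenyl-4-hydroxy- or 4-alkoxycyclobutenones to hydroquinones and phenols (Moore rearrangement). No stereocentre is created; the racemic C4 centre of 20 becomes the planar D5 carbon. The step needs torquoselectivity, which the oxygen donor on C4 secures, and the regiochemistry is already fixed in step 11: the squarate carbons become D1, D6, D5 and D2, the vinyl carbons D4 and D3, and only D2 emerges as a free OH. Dilute, degassed, acid-free toluene should protect the acid-labile enol ether of 20 and the electron-rich phenol 23.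

Step 13
Reactants: 12 5-bromo-2-fluoroisophthalaldehyde
Product: 24 2,2'-(5-bromo-2-fluoro-1,3-phenylene)bis(1,3-dioxolane)
Conditions: ethylene glycol, TsOH·H2O (cat.), toluene, reflux, Dean–Stark
Reagents that add atoms: ethylene glycol, OCCO
Why: Acid-catalysed acetalisation with azeotropic removal of water, which masks both formyl groups against the vinyllithium of step 16 and switches off the SNAr activation of the fluoride.

Step 14
Reactants: 24 2,2'-(5-bromo-2-fluoro-1,3-phenylene)bis(1,3-dioxolane)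
Product: 25 3,5-bis(1,3-dioxolan-2-yl)-4-fluorophenol
Conditions: Pd2(dba)3 (2 mol %), tBuXPhos (8 mol %), KOH, 1,4-dioxane/H2O, 100 °C; then pH 7 phosphate buffer
Reagents that add atoms: potassium hydroxide, [K+].[OH-]
Why: Palladium-catalysed hydroxylation of the aryl bromide as in step 9; the C–F bond flanked by acetals is not activated towards hydroxide, and the neutral work-up keeps the acetals.

Step 15
Reactants: 25 3,5-bis(1,3-dioxolan-2-yl)-4-fluorophenol; 2 3-chloro-4-methoxycyclobut-3-ene-1,2-dione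
Product: 26 3-[3,5-bis(1,3-dioxolan-2-yl)-4-fluorophenoxy]-4-methoxycyclobut-3-ene-1,2-dione
Conditions: iPr2NEt, CH2Cl2, −78 → 0 °C (25 added to 1.2 equiv of 2)
Reagents that add atoms: none
Why: Vinylogous acyl substitution at the chloride-bearing carbon as in steps 2 and 10; the acetals are stable to the amine-buffered medium.

Step 16
Reactants: 26 3-[3,5-bis(1,3-dioxolan-2-yl)-4-fluorophenoxy]-4-methoxycyclobut-3-ene-1,2-dione; 5 methyl vinyl ether
Product: 28 (±)-2-[3,5-bis(1,3-dioxolan-2-yl)-4-fluorophenoxy]-3,4-dimethoxy-4-(1-methoxyethenyl)cyclobut-2-en-1-one, via lithium cyclobutenolate 27 (not isolated)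
Conditions: 5 (3 equiv), t-BuLi, THF, −78 → 0 °C; then 26, −78 °C; then MeOTf, −78 → 0 °C
Reagents that add atoms: methyl trifluoromethanesulfonate (MeOTf), COS(=O)(=O)C(F)(F)F
Why: Organolithium 1,2-addition to the squarate carbonyl vinylogous to the aryloxy group with in-situ O-methylation, as in steps 3 and 11; at −78 °C the squarate carbonyl reacts far faster than the acetals or the aryl fluoride, and the racemic centre is transient.

Step 17
Reactants: 28 (±)-2-[3,5-bis(1,3-dioxolan-2-yl)-4-fluorophenoxy]-3,4-dimethoxy-4-(1-methoxyethenyl)cyclobut-2-en-1-one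
Product: 31 2-[3,5-bis(1,3-dioxolan-2-yl)-4-fluorophenoxy]-3,4,5-trimethoxyphenol (dimer EF), via dienylketene 29 (not isolated), via cyclohexadienone 30 (not isolated)
Conditions: toluene (degassed, 0.02 M), 110 °C, Ar
Reagents that add atoms: none
Why: The same thermal 4π opening, 6π electrocyclisation and enolisation (Moore rearrangement) as in steps 4 and 12 should form ring F with F2 as the only free phenol; the acetals are stable to neutral thermolysis.

Step 18
Reactants: 24 2,2'-(5-bromo-2-fluoro-1,3-phenylene)bis(1,3-dioxolane); 32 2,4,6-trimethoxyphenol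
Product: 33 2,2'-[2-fluoro-5-(2,4,6-trimethoxyphenoxy)-1,3-phenylene]bis(1,3-dioxolane)
Conditions: CuI (10 mol %), picolinic acid (20 mol %), K3PO4, DMSO, 90 °C, Ar
Reagents that add atoms: none
Why: Ullmann-type copper-catalysed diaryl ether synthesis; the picolinic acid system tolerates di-ortho-substituted phenols, the aryl bromide is unhindered, and exclusion of air protects the electron-rich phenol.

Step 19
Reactants: 33 2,2'-[2-fluoro-5-(2,4,6-trimethoxyphenoxy)-1,3-phenylene]bis(1,3-dioxolane)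
Product: 34 2-fluoro-5-(2,4,6-trimethoxyphenoxy)benzene-1,3-dicarbaldehyde
Conditions: 2 M aq. HCl, THF, 40 °C
Reagents that add atoms: water, O
Why: Acid-catalysed acetal hydrolysis, which restores the two formyl groups that activate the fluoride; aryl methyl and diaryl ethers are stable to dilute acid.

Step 20
Reactants: 31 2-[3,5-bis(1,3-dioxolan-2-yl)-4-fluorophenoxy]-3,4,5-trimethoxyphenol; 34 2-fluoro-5-(2,4,6-trimethoxyphenoxy)benzene-1,3-dicarbaldehyde
Product: 35 2-{2-[3,5-bis(1,3-dioxolan-2-yl)-4-fluorophenoxy]-3,4,5-trimethoxyphenoxy}-5-(2,4,6-trimethoxyphenoxy)benzene-1,3-dicarbaldehyde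
Conditions: K2CO3, DMF, rt → 40 °C
Reagents that add atoms: none
Why: SNAr of the F2 phenoxide on the doubly ortho-formyl-activated fluoride of 34; the fluoride on ring E of 31 is flanked by acetals and so unactivated, which rules out self-condensation.

Step 21
Reactants: 35 tetramer EFGH with ring E as bis-dioxolane
Product: 36 2-[2-(4-fluoro-3,5-diformylphenoxy)-3,4,5-trimethoxyphenoxy]-5-(2,4,6-trimethoxyphenoxy)benzene-1,3-dicarbaldehyde (tetramer EFGH)
Conditions: 2 M aq. HCl, THF, 40 °C
Reagents that add atoms: water, O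
Why: Acid-catalysed acetal hydrolysis that unmasks the ring E formyl groups and thereby activates the ring E fluoride for the fragment union.

Step 22
Reactants: 23 tetramer ABCD with free D2 phenol; 36 fluoro tetra-aldehyde EFGH
Product: 37 protected octamer tetra-aldehyde (rings A–D as in 23, D2–O–E1 ether, rings E and G each 2,6-diformyl, ring F 4,5,6-trimethoxy, ring H 2,4,6-trimethoxyphenyl)
Conditions: K2CO3, DMF, rt
Reagents that add atoms: none
Why: SNAr of the D2 phenoxide on the ring E fluoride; fluoride is a far better nucleofuge than the aryloxide on the equally activated ring G, so with one equivalent of phenoxide at room temperature the G1–O–F2 ether should not be exchanged.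

Step 23
Reactants: 37 protected octamer tetra-aldehyde
Product: 39 octamer tetraphenol (E2, E6, G2 and G6 hydroxyls free; sixteen methyl ethers), via tetra-formate 38 (not isolated)
Conditions: mCPBA (6 equiv), CH2Cl2, 0 °C → rt; then MeOH, Et3N (cat.), rt, Ar
Reagents that add atoms: 3-chloroperbenzoic acid (mCPBA), OOC(=O)c1cccc(Cl)c1
Why: Four-fold Baeyer–Villiger oxidation in which every formyl group is ortho to an aryloxy donor, so aryl migration should prevail, followed by methanolysis of the formates; low temperature and limited excess of peracid should spare the electron-rich rings.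

Step 24
Reactants: 39 octamer tetraphenol
Product: 40 target CNP0319661.0 (icosahydroxy octamer)
Conditions: BBr3 (excess), CH2Cl2, −78 °C → rt; then H2O, 0 °C; reversed-phase purification under Ar
Reagents that add atoms: none
Why: Lewis acid mediated cleavage of aryl methyl ethers with BBr3 (boron coordination to the ether oxygen, bromide attack on methyl); diaryl ether bonds are not cleaved under these conditions, so all sixteen methyl groups should be removed to leave the twenty free hydroxyls.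

**Compound list**

1 | 3,4-dichlorocyclobut-3-ene-1,2-dione (squaryl dichloride) | ClC1=C(Cl)C(=O)C1=O | starting material
2 | 3-chloro-4-methoxycyclobut-3-ene-1,2-dione | COC1=C(Cl)C(=O)C1=O | intermediate
3 | 3,5-dimethoxyphenol | COc1cc(O)cc(OC)c1 | starting material
4 | 3-(3,5-dimethoxyphenoxy)-4-methoxycyclobut-3-ene-1,2-dione | COc1cc(OC)cc(OC2=C(OC)C(=O)C2=O)c1 | intermediate
5 | methyl vinyl ether | COC=C | starting material
6 | lithium 3-(3,5-dimethoxyphenoxy)-2-methoxy-1-(1-methoxyethenyl)-4-oxocyclobut-2-en-1-olate (not isolated) | COc1cc(OC)cc(OC2=C(OC)C([O-])(C(OC)=C)C2=O)c1.[Li+] | intermediate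
7 | (±)-2-(3,5-dimethoxyphenoxy)-3,4-dimethoxy-4-(1-methoxyethenyl)cyclobut-2-en-1-one | COc1cc(OC)cc(OC2=C(OC)C(OC)(C(OC)=C)C2=O)c1 | intermediate
8 | (Z)-dienylketene from 7 (not isolated) | COc1cc(OC)cc(OC(=C=O)/C(OC)=C(/OC)C(OC)=C)c1 | intermediate
9 | 2-(3,5-dimethoxyphenoxy)-3,4,5-trimethoxycyclohexa-2,4-dien-1-one (not isolated) | COc1cc(OC)cc(OC2=C(OC)C(OC)=C(OC)CC2=O)c1 | intermediate
10 | 2-(3,5-dimethoxyphenoxy)-3,4,5-trimethoxyphenol (dimer AB) | COc1cc(OC)cc(Oc2c(O)cc(OC)c(OC)c2OC)c1 | intermediate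
11 | 2-fluoroisophthalaldehyde | O=Cc1cccc(C=O)c1F | starting material
12 | 5-bromo-2-fluoroisophthalaldehyde | O=Cc1cc(Br)cc(C=O)c1F | intermediate
13 | 5-bromo-2-[2-(3,5-dimethoxyphenoxy)-3,4,5-trimethoxyphenoxy]benzene-1,3-dicarbaldehyde | COc1cc(OC)cc(Oc2c(Oc3c(C=O)cc(Br)cc3C=O)cc(OC)c(OC)c2OC)c1 | intermediate
14 | 5-bromo-2-[2-(3,5-dimethoxyphenoxy)-3,4,5-trimethoxyphenoxy]-1,3-phenylene diformate (not isolated) | COc1cc(OC)cc(Oc2c(Oc3c(OC=O)cc(Br)cc3OC=O)cc(OC)c(OC)c2OC)c1 | intermediate
15 | 5-bromo-2-[2-(3,5-dimethoxyphenoxy)-3,4,5-trimethoxyphenoxy]benzene-1,3-diol | COc1cc(OC)cc(Oc2c(Oc3c(O)cc(Br)cc3O)cc(OC)c(OC)c2OC)c1 | intermediate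
16 | 1-(4-bromo-2,6-dimethoxyphenoxy)-2-(3,5-dimethoxyphenoxy)-3,4,5-trimethoxybenzene | COc1cc(OC)cc(Oc2c(Oc3c(OC)cc(Br)cc3OC)cc(OC)c(OC)c2OC)c1 | intermediate
17 | 4-[2-(3,5-dimethoxyphenoxy)-3,4,5-trimethoxyphenoxy]-3,5-dimethoxyphenol (trimer ABC) | COc1cc(OC)cc(Oc2c(Oc3c(OC)cc(O)cc3OC)cc(OC)c(OC)c2OC)c1 | intermediate
18 | 3-{4-[2-(3,5-dimethoxyphenoxy)-3,4,5-trimethoxyphenoxy]-3,5-dimethoxyphenoxy}-4-methoxycyclobut-3-ene-1,2-dione | COc1cc(OC)cc(Oc2c(Oc3c(OC)cc(OC4=C(OC)C(=O)C4=O)cc3OC)cc(OC)c(OC)c2OC)c1 | intermediate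
19 | lithium cyclobutenolate from 18 (4-oxido adduct, not isolated) | COc1cc(OC)cc(Oc2c(Oc3c(OC)cc(OC4=C(OC)C([O-])(C(OC)=C)C4=O)cc3OC)cc(OC)c(OC)c2OC)c1.[Li+] | intermediate
20 | (±)-2-{4-[2-(3,5-dimethoxyphenoxy)-3,4,5-trimethoxyphenoxy]-3,5-dimethoxyphenoxy}-3,4-dimethoxy-4-(1-methoxyethenyl)cyclobut-2-en-1-one | COc1cc(OC)cc(Oc2c(Oc3c(OC)cc(OC4=C(OC)C(OC)(C(OC)=C)C4=O)cc3OC)cc(OC)c(OC)c2OC)c1 | intermediate
21 | (Z)-dienylketene from 20 (not isolated) | COc1cc(OC)cc(Oc2c(Oc3c(OC)cc(OC(=C=O)/C(OC)=C(/OC)C(OC)=C)cc3OC)cc(OC)c(OC)c2OC)c1 | intermediate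
22 | 2-(trimer ABC-oxy)-3,4,5-trimethoxycyclohexa-2,4-dien-1-one (not isolated) | COc1cc(OC)cc(Oc2c(Oc3c(OC)cc(OC4=C(OC)C(OC)=C(OC)CC4=O)cc3OC)cc(OC)c(OC)c2OC)c1 | intermediate
23 | 2-{4-[2-(3,5-dimethoxyphenoxy)-3,4,5-trimethoxyphenoxy]-3,5-dimethoxyphenoxy}-3,4,5-trimethoxyphenol (tetramer ABCD, free D2 phenol) | COc1cc(OC)cc(Oc2c(Oc3c(OC)cc(Oc4c(O)cc(OC)c(OC)c4OC)cc3OC)cc(OC)c(OC)c2OC)c1 | intermediate
24 | 2,2'-(5-bromo-2-fluoro-1,3-phenylene)bis(1,3-dioxolane) | Fc1c(C2OCCO2)cc(Br)cc1C1OCCO1 | intermediate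
25 | 3,5-bis(1,3-dioxolan-2-yl)-4-fluorophenol | Oc1cc(C2OCCO2)c(F)c(C2OCCO2)c1 | intermediate
26 | 3-[3,5-bis(1,3-dioxolan-2-yl)-4-fluorophenoxy]-4-methoxycyclobut-3-ene-1,2-dione | COC1=C(Oc2cc(C3OCCO3)c(F)c(C3OCCO3)c2)C(=O)C1=O | intermediate
27 | lithium cyclobutenolate from 26 (4-oxido adduct, not isolated) | COC1=C(Oc2cc(C3OCCO3)c(F)c(C3OCCO3)c2)C(=O)C1([O-])C(OC)=C.[Li+] | intermediate
28 | (±)-2-[3,5-bis(1,3-dioxolan-2-yl)-4-fluorophenoxy]-3,4-dimethoxy-4-(1-methoxyethenyl)cyclobut-2-en-1-one | COC1=C(Oc2cc(C3OCCO3)c(F)c(C3OCCO3)c2)C(=O)C1(OC)C(OC)=C | intermediate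
29 | (Z)-dienylketene from 28 (not isolated) | O=C=C(Oc1cc(C2OCCO2)c(F)c(C2OCCO2)c1)/C(OC)=C(/OC)C(OC)=C | intermediate
30 | 2-[3,5-bis(1,3-dioxolan-2-yl)-4-fluorophenoxy]-3,4,5-trimethoxycyclohexa-2,4-dien-1-one (not isolated) | O=C1CC(OC)=C(OC)C(OC)=C1Oc1cc(C2OCCO2)c(F)c(C2OCCO2)c1 | intermediate
31 | 2-[3,5-bis(1,3-dioxolan-2-yl)-4-fluorophenoxy]-3,4,5-trimethoxyphenol (dimer EF) | COc1cc(O)c(Oc2cc(C3OCCO3)c(F)c(C3OCCO3)c2)c(OC)c1OC | intermediate
32 | 2,4,6-trimethoxyphenol | COc1cc(OC)c(O)c(OC)c1 | starting material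
33 | 2,2'-[2-fluoro-5-(2,4,6-trimethoxyphenoxy)-1,3-phenylene]bis(1,3-dioxolane) | COc1cc(OC)c(Oc2cc(C3OCCO3)c(F)c(C3OCCO3)c2)c(OC)c1 | intermediate
34 | 2-fluoro-5-(2,4,6-trimethoxyphenoxy)benzene-1,3-dicarbaldehyde | COc1cc(OC)c(Oc2cc(C=O)c(F)c(C=O)c2)c(OC)c1 | intermediate
35 | 2-{2-[3,5-bis(1,3-dioxolan-2-yl)-4-fluorophenoxy]-3,4,5-trimethoxyphenoxy}-5-(2,4,6-trimethoxyphenoxy)benzene-1,3-dicarbaldehyde | COc1cc(Oc2c(C=O)cc(Oc3c(OC)cc(OC)cc3OC)cc2C=O)c(Oc2cc(C3OCCO3)c(F)c(C3OCCO3)c2)c(OC)c1OC | intermediate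
36 | 2-[2-(4-fluoro-3,5-diformylphenoxy)-3,4,5-trimethoxyphenoxy]-5-(2,4,6-trimethoxyphenoxy)benzene-1,3-dicarbaldehyde (tetramer EFGH) | COc1cc(Oc2c(C=O)cc(Oc3c(OC)cc(OC)cc3OC)cc2C=O)c(Oc2cc(C=O)c(F)c(C=O)c2)c(OC)c1OC | intermediate
37 | protected octamer tetra-aldehyde (E2, E6, G2, G6 formyl; sixteen methyl ethers) | COc1cc(OC)cc(Oc2c(Oc3c(OC)cc(Oc4c(Oc5c(C=O)cc(Oc6c(Oc7c(C=O)cc(Oc8c(OC)cc(OC)cc8OC)cc7C=O)cc(OC)c(OC)c6OC)cc5C=O)cc(OC)c(OC)c4OC)cc3OC)cc(OC)c(OC)c2OC)c1 | intermediate
38 | octamer tetra-formate (E2, E6, G2, G6 formyloxy; not isolated) | COc1cc(OC)cc(Oc2c(Oc3c(OC)cc(Oc4c(Oc5c(OC=O)cc(Oc6c(Oc7c(OC=O)cc(Oc8c(OC)cc(OC)cc8OC)cc7OC=O)cc(OC)c(OC)c6OC)cc5OC=O)cc(OC)c(OC)c4OC)cc3OC)cc(OC)c(OC)c2OC)c1 | intermediate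
39 | octamer tetraphenol (E2, E6, G2, G6 hydroxyl; sixteen methyl ethers) | COc1cc(OC)cc(Oc2c(Oc3c(OC)cc(Oc4c(Oc5c(O)cc(Oc6c(Oc7c(O)cc(Oc8c(OC)cc(OC)cc8OC)cc7O)cc(OC)c(OC)c6OC)cc5O)cc(OC)c(OC)c4OC)cc3OC)cc(OC)c(OC)c2OC)c1 | intermediate
40 | CNP0319661.0 (icosahydroxy octamer) | Oc1cc(O)cc(Oc2c(Oc3c(O)cc(Oc4c(Oc5c(O)cc(Oc6c(Oc7c(O)cc(Oc8c(O)cc(O)cc8O)cc7O)cc(O)c(O)c6O)cc5O)cc(O)c(O)c4O)cc3O)cc(O)c(O)c2O)c1 | target

**Step count**

Total: 24 steps. Longest linear sequence: 14 steps (1 → 2 → 4 → 7 → 10 → 13 → 15 → 16 → 17 → 18 → 20 → 23 → 37 → 39 → 40; steps 1–4, 6–12, 22–24).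

**Three steps most likely to fail**

1. Step 11 (and its analogues, steps 3 and 16). The organolithium may attack the carbonyl vinylogous to the methoxy group instead; that would put the aryloxy group meta to the new phenol after ring expansion. The alkoxide may also ring-open or decompose before it is O-methylated. Steps 3 and 16, run on cheap material, should show the regiochemical preference before trimer 17 is committed.
Fallback: set out from 17 and build ring D from a bought arene. Ullmann coupling of 17 with commercial 2-bromo-3,4,5-trimethoxybenzaldehyde (COc1cc(C=O)c(Br)c(OC)c1OC; CuI, picolinic acid, K3PO4, DMSO, 90 °C), where the ortho formyl group assists the coupling, should give 2-(trimer ABC-oxy)-3,4,5-trimethoxybenzaldehyde F1. Baeyer–Villiger oxidation with mCPBA should give the aryl formate F2, and methanolysis (MeOH, cat. Et3N) returns to the route at 23.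

2. Step 12 (and its analogues, steps 4 and 17). The ring opening may proceed with the wrong sense of rotation, the dienylketene may be intercepted by the product phenol or by traces of water before it cyclises, or the enol ether may hydrolyse on the way.
Fallback: set out from 17 and use a pre-formed ring D with a benzyl-protected D2 oxygen. Bromination of commercial 3,4,5-trimethoxyphenol (COc1cc(O)cc(OC)c1OC) with NBS ortho to the hydroxyl should give 2-bromo-3,4,5-trimethoxyphenol F3. Benzylation (BnBr, K2CO3, DMF) should give 1-(benzyloxy)-2-bromo-3,4,5-trimethoxybenzene F4. Ullmann coupling of 17 with F4 (CuI, 2,2,6,6-tetramethylheptane-3,5-dione, Cs2CO3, NMP, 120 °C) should give the D2 benzyl ether of tetramer ABCD F5, and hydrogenolysis (H2, Pd/C, EtOAc) returns to the route at 23.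

3. Step 24. Cleavage of sixteen methyl ethers may stop short, and the free polyphenol, with three pyrogallol-type rings, may oxidise in air during isolation.
Fallback: set out from 39 and isolate through a stable derivative. The ethers are cleaved with AlCl3/EtSH (hard acid, soft nucleophile) in CH2Cl2; the crude polyphenol is not isolated but peracetylated (Ac2O, pyridine, DMAP) to the icosaacetate of the target F6, which can be purified on silica and separated from under-cleaved material. Deacetylation under argon (cat. NaOMe, degassed MeOH, then acidic resin) returns to the route at 40.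

**Further compounds**

F1 | step 11 | 2-{4-[2-(3,5-dimethoxyphenoxy)-3,4,5-trimethoxyphenoxy]-3,5-dimethoxyphenoxy}-3,4,5-trimethoxybenzaldehyde | COc1cc(OC)cc(Oc2c(Oc3c(OC)cc(Oc4c(C=O)cc(OC)c(OC)c4OC)cc3OC)cc(OC)c(OC)c2OC)c1
F2 | step 11 | 2-{4-[2-(3,5-dimethoxyphenoxy)-3,4,5-trimethoxyphenoxy]-3,5-dimethoxyphenoxy}-3,4,5-trimethoxyphenyl formate | COc1cc(OC)cc(Oc2c(Oc3c(OC)cc(Oc4c(OC=O)cc(OC)c(OC)c4OC)cc3OC)cc(OC)c(OC)c2OC)c1
F3 | step 12 | 2-bromo-3,4,5-trimethoxyphenol | COc1cc(O)c(Br)c(OC)c1OC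
F4 | step 12 | 1-(benzyloxy)-2-bromo-3,4,5-trimethoxybenzene | COc1cc(OCc2ccccc2)c(Br)c(OC)c1OC
F5 | step 12 | D2 benzyl ether of tetramer ABCD 23 | COc1cc(OC)cc(Oc2c(Oc3c(OC)cc(Oc4c(OCc5ccccc5)cc(OC)c(OC)c4OC)cc3OC)cc(OC)c(OC)c2OC)c1
F6 | step 24 | icosaacetate of target 40 | CC(=O)Oc1cc(OC(C)=O)cc(Oc2c(Oc3c(OC(C)=O)cc(Oc4c(Oc5c(OC(C)=O)cc(Oc6c(Oc7c(OC(C)=O)cc(Oc8c(OC(C)=O)cc(OC(C)=O)cc8OC(C)=O)cc7OC(C)=O)cc(OC(C)=O)c(OC(C)=O)c6OC(C)=O)cc5OC(C)=O)cc(OC(C)=O)c(OC(C)=O)c4OC(C)=O)cc3OC(C)=O)cc(OC(C)=O)c(OC(C)=O)c2OC(C)=O)c1
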